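The route rests on disconnecting C9–C10 (cembrane numbering), the bond shared by the butenolide and the 14-membered carbocycle. The butenolide is read as a masked (Z)-γ-hydroxy-acrylate: a Nozaki–Hiyama–Kishi reaction of a (Z)-β-iodoacrylate (C9) with a tethered aldehyde (C10) closes the macrocycle, creates C10, and the C19 ester on C8, cis to the new alkoxide across C8=C9, lactonises in the same operation, giving ovatodiolide. The precursor is an open-chain iodo ester aldehyde that already carries the trans α-methylene lactone (C1, C14), assembled by an enantioselective allylboration–lactonisation of two fragments. A last singlet-oxygen ene reaction at C4=C5 installs the 5-hydroperoxide and the 4-methylene group.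

Key step: step 16

Remark on numbering and configuration: cembrane numbering is used throughout (C1 ring-fusion CH bearing the lactone α-carbon C15; C4 bears C18; C8, C9, C10 are the α-, β- and γ-carbons of the butenolide and C19 its carbonyl; C14 is the lactone O–CH; C16 is the lactone carbonyl and C17 its exocyclic methylene); the SMILES is read as the trans-fused α-methylene lactone with 1R, 5R, 10R, 14S and 12E.

Step 1
Reactants: 1 hexa-1,5-diyne
Product: 2 (hexa-1,5-diyn-1-yl)trimethylsilane
Conditions: n-BuLi (0.33 equiv), THF, −78 °C; Me3SiCl, −78 °C → rt; 1 in threefold excess, recovered by distillation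
Reagents that add atoms: chlorotrimethylsilane, C[Si](C)(C)Cl
Why: Acetylide silylation run as a statistical desymmetrisation, in which the excess of 1 keeps bis-silylation low and the silyl group blocks one alkyne so that only the other is carbometalated in step 2.

Step 2
Reactants: 2 (hexa-1,5-diyn-1-yl)trimethylsilane
Product: 4 (3E)-4-methyl-8-(trimethylsilyl)oct-3-en-7-yn-1-ol, via alkenylalane 3 (not isolated)
Conditions: Me3Al (2 equiv), Cp2ZrCl2 (0.2 equiv), CH2Cl2, 0 °C → rt; then n-BuLi, THF, −78 °C; ethylene oxide, −78 → 0 °C; aq. NH4Cl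
Reagents that add atoms: trimethylaluminium, C[Al](C)C; ethylene oxide, C1CO1
Why: Negishi carboalumination adds methyl and aluminium syn across the free terminal alkyne with methyl on the internal carbon, and the derived alanate opens ethylene oxide with retention, which fixes the E geometry of C4=C5 and adds C6 and C7.

Step 3
Reactants: 4 (3E)-4-methyl-8-(trimethylsilyl)oct-3-en-7-yn-1-ol
Product: 5 [(5E)-8-bromo-5-methyloct-5-en-1-yn-1-yl]trimethylsilane
Conditions: CBr4, PPh3, CH2Cl2, 0 °C
Reagents that add atoms: tetrabromomethane, BrC(Br)(Br)Br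
Why: The Appel reaction converts the primary alcohol into the bromide under neutral conditions that leave the silyl alkyne and the trisubstituted olefin untouched.

Step 4
Reactants: 5 [(5E)-8-bromo-5-methyloct-5-en-1-yn-1-yl]trimethylsilane; 6 prop-2-yn-1-ol
Product: 9 (2Z,5E)-2-(iodomethylidene)-6-methyl-10-(trimethylsilyl)dec-5-en-9-yn-1-ol, via Grignard reagent 7 (not isolated), via alkenylmagnesium alkoxide chelate 8 (not isolated)
Conditions: Mg, THF, rt; then 6 pretreated with i-PrMgCl (1.0 equiv, THF, −20 °C), CuI (10 mol %), THF, −10 °C → rt; then iodine, −40 → 0 °C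
Reagents that add atoms: iodine, [I][I]
Why: Copper-catalysed anti-carbomagnesiation of the magnesium alkoxide of propargyl alcohol puts the alkyl group of 7 on the internal alkyne carbon and magnesium on the terminal carbon on the alkoxide side (five-membered chelate 8), and iodinolysis of the C–Mg bond with retention leaves iodine cis to CH2OH, which sets the Z geometry of C8=C9.

Step 5
Reactants: 9 (2Z,5E)-2-(iodomethylidene)-6-methyl-10-(trimethylsilyl)dec-5-en-9-yn-1-ol
Product: 11 tert-butyl{[(2Z,5E)-2-(iodomethylidene)-6-methyldec-5-en-9-yn-1-yl]oxy}dimethylsilane, via bis-silyl enyne 10 (not isolated)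
Conditions: TBSCl, imidazole, CH2Cl2, 0 °C → rt; then MeOH, K2CO3 (1.5 equiv), rt
Reagents that add atoms: tert-butyldimethylsilyl chloride, CC(C)(C)[Si](C)(C)Cl
Why: Silylation of the allylic alcohol followed in the same flask by methanolysis of the alkynyl C–Si bond, which does not touch the silyl ether, frees the terminal alkyne while C19 stays protected.

Step 6
Reactants: 11 tert-butyl{[(2Z,5E)-2-(iodomethylidene)-6-methyldec-5-en-9-yn-1-yl]oxy}dimethylsilane
Product: 12 methyl (6E,10Z)-10-{[tert-butyl(dimethyl)silyl]oxymethyl}-11-iodo-6-methylundeca-6,10-dien-2-ynoate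
Conditions: LiN(i-Pr)2 (1.05 equiv), THF, −78 °C; ClCO2Me, −78 → −20 °C
Reagents that add atoms: methyl chloroformate, COC(Cl)=O
Why: Deprotonation of the terminal alkyne, the only acidic C–H, and C-acylation of the lithium acetylide with the chloroformate gives the ynoate (C16), the alkenyl iodide being stable to the amide base at low temperature.

Step 7
Reactants: 12 methyl (6E,10Z)-10-{[tert-butyl(dimethyl)silyl]oxymethyl}-11-iodo-6-methylundeca-6,10-dien-2-ynoate
Product: 14 methyl (2Z,6E,10Z)-10-{[tert-butyl(dimethyl)silyl]oxymethyl}-11-iodo-6-methyl-2-[(4,4,5,5-tetramethyl-1,3,2-dioxaborolan-2-yl)methyl]undeca-2,6,10-trienoate, via alumino enoate 13 (not isolated)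
Conditions: i-Bu2AlH (1.3 equiv), HMPA, THF, 0 °C; then ICH2Bpin, 0 °C → rt; aq. potassium sodium tartrate
Reagents that add atoms: 2-(iodomethyl)-4,4,5,5-tetramethyl-1,3,2-dioxaborolane, ICB1OC(C)(C)C(C)(C)O1
Why: Conjugate hydroalumination of the ynoate by the i-Bu2AlH–HMPA complex is a syn addition (H to C1, Al to C15), and C-alkylation of 13 by the iodomethylboronate with retention gives the 2-(borylmethyl)enoate with the C2 chain cis to the ester and trans to CH2B, the geometry that an anti allylboration requires.

Step 8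
Reactants: 15 but-3-yn-1-ol
Product: 16 (but-3-yn-1-yloxy)(tert-butyl)dimethylsilane
Conditions: TBSCl, imidazole, CH2Cl2, rt
Reagents that add atoms: tert-butyldimethylsilyl chloride, CC(C)(C)[Si](C)(C)Cl
Why: Standard silyl ether formation protects the future C10 oxygen through the organoaluminium chemistry and the allylboration.

Step 9
Reactants: 16 (but-3-yn-1-yloxy)(tert-butyl)dimethylsilane
Product: 18 (2E)-5-{[tert-butyl(dimethyl)silyl]oxy}-3-methylpent-2-en-1-ol, via alkenylalane 17 (not isolated)
Conditions: Me3Al (2 equiv), Cp2ZrCl2 (0.2 equiv), CH2Cl2, 0 °C → rt; then n-BuLi, THF, −78 °C; (CH2O)n, −78 °C → rt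
Reagents that add atoms: trimethylaluminium, C[Al](C)C; paraformaldehyde (as formaldehyde), C=O
Why: Negishi carboalumination (syn addition, methyl on the internal carbon) and hydroxymethylation of the alanate with retention give the E trisubstituted C12=C13 olefin with C14 in place.

Step 10
Reactants: 18 (2E)-5-{[tert-butyl(dimethyl)silyl]oxy}-3-methylpent-2-en-1-ol
Product: 19 (2E)-5-{[tert-butyl(dimethyl)silyl]oxy}-3-methylpent-2-enal
Conditions: MnO2, CH2Cl2, rt
Reagents that add atoms: none
Why: MnO2 oxidises the allylic alcohol to the enal without touching the silyl ether and without E/Z isomerisation.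

Step 11
Reactants: 14 (Z)-2-(borylmethyl)enoate; 19 (2E)-5-{[tert-butyl(dimethyl)silyl]oxy}-3-methylpent-2-enal
Product: 22 (4R,5S)-5-[(1E)-4-hydroxy-2-methylbut-1-en-1-yl]-4-[(3E,7Z)-7-(hydroxymethyl)-8-iodo-3-methylocta-3,7-dien-1-yl]-3-methylideneoxolan-2-one, via pinacol borate of the anti adduct 20 (not isolated), via bis-silyl lactone 21 (not isolated)
Conditions: (R)-3,3'-bis(2,4,6-triisopropylphenyl)-1,1'-binaphthyl-2,2'-diyl hydrogen phosphate (10 mol %), 4 Å molecular sieves, toluene, −20 °C → rt; then MeOH, p-TsOH·H2O (0.2 equiv), rt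
Reagents that add atoms: none
Why: Chiral phosphoric acid-catalysed allylboration through a closed chair transition state, in which the acid holds the boronate oxygen and the formyl hydrogen and should direct the allyl unit to the Re face of 19 (14S) while the boronate geometry places the C2 chain equatorial to give the anti adduct (1R); acid methanolysis then cleaves the borate, closes the trans α-methylene-γ-butyrolactone by attack of the C14 oxygen on the ester and removes both silyl ethers.

Step 12
Reactants: 22 lactone diol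
Product: 23 (4R,5S)-4-[(3E,7Z)-7-formyl-8-iodo-3-methylocta-3,7-dien-1-yl]-5-[(1E)-4-hydroxy-2-methylbut-1-en-1-yl]-3-methylideneoxolan-2-one
Conditions: MnO2, CH2Cl2, rt
Reagents that add atoms: none
Why: MnO2 oxidises only the allylic C19 alcohol to the (Z)-β-iodo enal and leaves the homoallylic C10 alcohol, the olefins and the lactone untouched.

Step 13
Reactants: 23 (Z)-β-iodo enal
Product: 24 (2Z,5E)-8-{(2S,3R)-2-[(1E)-4-hydroxy-2-methylbut-1-en-1-yl]-4-methylidene-5-oxooxolan-3-yl}-2-(iodomethylidene)-6-methyloct-5-enoic acid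
Conditions: NaClO2, NaH2PO4, 2-methylbut-2-ene, t-BuOH/H2O, 0 °C → rt
Reagents that add atoms: sodium chlorite, [Na+].[O-]Cl=O
Why: Pinnick oxidation converts the enal into the acid with the alkene scavenger taking up hypochlorite, conditions that tolerate the free alcohol, the alkenyl iodide and the α-methylene lactone and preserve the Z geometry.

Step 14
Reactants: 24 (Z)-β-iodoacrylic acid
Product: 25 methyl (2Z,5E)-8-{(2S,3R)-2-[(1E)-4-hydroxy-2-methylbut-1-en-1-yl]-4-methylidene-5-oxooxolan-3-yl}-2-(iodomethylidene)-6-methyloct-5-enoate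
Conditions: MeI, KHCO3, DMF, rt
Reagents that add atoms: iodomethane, CI
Why: O-Alkylation of the carboxylate under bicarbonate conditions, too mild to alkylate the primary alcohol or open the lactone, gives the methyl ester that serves as acyl donor in step 16.

Step 15
Reactants: 25 hydroxy (Z)-β-iodoacrylate
Product: 26 methyl (2Z,5E)-2-(iodomethylidene)-6-methyl-8-{(2S,3R)-4-methylidene-2-[(1E)-2-methyl-4-oxobut-1-en-1-yl]-5-oxooxolan-3-yl}oct-5-enoate
Conditions: Dess–Martin periodinane, NaHCO3, CH2Cl2, 0 °C; used at once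
Reagents that add atoms: none
Why: Buffered Dess–Martin oxidation gives the β,γ-unsaturated C10 aldehyde without the acid or base that would move the C12=C13 olefin into conjugation.

Step 16
Reactants: 26 iodo ester aldehyde
Product: 28 ovatodiolide, via macrocyclic hydroxy ester 27 (not isolated)
Conditions: CrCl2 (10 equiv), NiCl2 (0.1 equiv), degassed DMSO/THF, slow addition of 26 (final 0.002 M), rt; aq. NH4Cl
Reagents that add atoms: none
Why: Zerovalent nickel, formed from NiCl2 by CrCl2, inserts into the C9–I bond and hands the alkenyl group to chromium with retention, and the resulting (Z)-alkenylchromium species (trivalent chromium) adds to the C10 aldehyde; the chromium alkoxide so formed lies cis to the C19 methyl ester across C8=C9 and displaces methoxide. The closest known reaction type is the Nozaki–Hiyama–Kishi macrocyclisation, combined with the known direct butenolide formation from (Z)-β-iodoacrylates and aldehydes under the same conditions. The 14-membered carbocycle closes by a 14-exo-trig carbonyl addition under high dilution and the butenolide by a 5-exo-trig lactonisation that the Z olefin enforces geometrically. C10 is set under substrate control: the trans-lactone, the two E trisubstituted olefins and the Z-iodoacrylate leave the closing chain few conformations, and attack on the aldehyde face that keeps the C10 oxygen on the periphery of the forming ring should give the 10R carbinol. The step needs chemoselective activation of the C–I bond (the allylic lactone, the enoate and the α-methylene lactone are inert to divalent chromium and to organochromium reagents, which add only to the aldehyde) and freedom from base, which the neutral CrCl2 medium provides, so that the β,γ-unsaturated aldehyde does not slip into conjugation.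

Step 17
Reactants: 28 ovatodiolide
Product: 29 4-methylene-5β-hydroperoxyovatodiolide
Conditions: O2, visible light, tetraphenylporphyrin (cat.), CH2Cl2, −20 °C; chromatography
Reagents that add atoms: dioxygen, O=O
Why: Schenck ene reaction, in which electrophilic singlet oxygen attacks only the electron-rich C4=C5 olefin (C12=C13 is deactivated by the allylic lactone oxygen and the two enoate olefins are inert), bonds to C5 on the outer face of the ring anti to the transannular butenolide, which should give 5R, and takes a hydrogen from the freely rotating C18 methyl group on the more crowded side of the olefin in preference to the ring-constrained C6 hydrogens, so that the double bond moves to C4=C18; the 4-hydroperoxy-5-ene regioisomer is the expected minor product and is removed by chromatography.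

Compound list
1 | hexa-1,5-diyne | C#CCCC#C | starting material
2 | (hexa-1,5-diyn-1-yl)trimethylsilane | C#CCCC#C[Si](C)(C)C | intermediate
3 | dimethyl[(1E)-2-methyl-6-(trimethylsilyl)hex-1-en-5-yn-1-yl]alumane | C[Al](C)/C=C(\C)CCC#C[Si](C)(C)C | intermediate (not isolated)
4 | (3E)-4-methyl-8-(trimethylsilyl)oct-3-en-7-yn-1-ol | OCC/C=C(\C)CCC#C[Si](C)(C)C | intermediate
5 | [(5E)-8-bromo-5-methyloct-5-en-1-yn-1-yl]trimethylsilane | BrCC/C=C(\C)CCC#C[Si](C)(C)C | intermediate
6 | prop-2-yn-1-ol | C#CCO | starting material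
7 | bromo[(3E)-4-methyl-8-(trimethylsilyl)oct-3-en-7-yn-1-yl]magnesium | Br[Mg]CC/C=C(\C)CCC#C[Si](C)(C)C | intermediate (not isolated)
8 | 4-[(3E)-4-methyl-8-(trimethylsilyl)oct-3-en-7-yn-1-yl]-2,5-dihydro-1,2-oxamagnesole (chelated Z-alkenylmagnesium alkoxide) | C[Si](C)(C)C#CCC/C(C)=C/CCC1=C[Mg]OC1 | intermediate (not isolated)
9 | (2Z,5E)-2-(iodomethylidene)-6-methyl-10-(trimethylsilyl)dec-5-en-9-yn-1-ol | OC/C(=C\I)CC/C=C(\C)CCC#C[Si](C)(C)C | intermediate
10 | tert-butyl{[(2Z,5E)-2-(iodomethylidene)-6-methyl-10-(trimethylsilyl)dec-5-en-9-yn-1-yl]oxy}dimethylsilane | CC(C)(C)[Si](C)(C)OC/C(=C\I)CC/C=C(\C)CCC#C[Si](C)(C)C | intermediate (not isolated)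
11 | tert-butyl{[(2Z,5E)-2-(iodomethylidene)-6-methyldec-5-en-9-yn-1-yl]oxy}dimethylsilane | CC(C)(C)[Si](C)(C)OC/C(=C\I)CC/C=C(\C)CCC#C | intermediate
12 | methyl (6E,10Z)-10-{[tert-butyl(dimethyl)silyl]oxymethyl}-11-iodo-6-methylundeca-6,10-dien-2-ynoate | CC(C)(C)[Si](C)(C)OC/C(=C\I)CC/C=C(\C)CCC#CC(=O)OC | intermediate
13 | methyl (2E,6E,10Z)-2-[bis(2-methylpropyl)alumanyl]-10-{[tert-butyl(dimethyl)silyl]oxymethyl}-11-iodo-6-methylundeca-2,6,10-trienoate (C4 chain cis to the ester) | CC(C)(C)[Si](C)(C)OC/C(=C\I)CC/C=C(\C)CC/C=C(\C(=O)OC)[Al](CC(C)C)CC(C)C | intermediate (not isolated)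
14 | methyl (2Z,6E,10Z)-10-{[tert-butyl(dimethyl)silyl]oxymethyl}-11-iodo-6-methyl-2-[(4,4,5,5-tetramethyl-1,3,2-dioxaborolan-2-yl)methyl]undeca-2,6,10-trienoate | CC(C)(C)[Si](C)(C)OC/C(=C\I)CC/C=C(\C)CC/C=C(\C(=O)OC)CB1OC(C)(C)C(C)(C)O1 | intermediate
15 | but-3-yn-1-ol | C#CCCO | starting material
16 | (but-3-yn-1-yloxy)(tert-butyl)dimethylsilane | C#CCCO[Si](C)(C)C(C)(C)C | intermediate
17 | {(1E)-4-[tert-butyl(dimethyl)silyl]oxy-2-methylbut-1-en-1-yl}dimethylalumane | C[Al](C)/C=C(\C)CCO[Si](C)(C)C(C)(C)C | intermediate (not isolated)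
18 | (2E)-5-{[tert-butyl(dimethyl)silyl]oxy}-3-methylpent-2-en-1-ol | OC/C=C(\C)CCO[Si](C)(C)C(C)(C)C | intermediate
19 | (2E)-5-{[tert-butyl(dimethyl)silyl]oxy}-3-methylpent-2-enal | O=C/C=C(\C)CCO[Si](C)(C)C(C)(C)C | intermediate
20 | methyl (3R,6E,10Z)-10-{[tert-butyl(dimethyl)silyl]oxymethyl}-3-[(1S,2E)-5-{[tert-butyl(dimethyl)silyl]oxy}-3-methyl-1-[(4,4,5,5-tetramethyl-1,3,2-dioxaborolan-2-yl)oxy]pent-2-en-1-yl]-11-iodo-6-methyl-2-methylideneundeca-6,10-dienoate | COC(=O)C(=C)[C@@H](CC/C(C)=C/CC/C(CO[Si](C)(C)C(C)(C)C)=C/I)[C@@H](OB1OC(C)(C)C(C)(C)O1)/C=C(\C)CCO[Si](C)(C)C(C)(C)C | intermediate (not isolated)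
21 | (4R,5S)-5-[(1E)-4-{[tert-butyl(dimethyl)silyl]oxy}-2-methylbut-1-en-1-yl]-4-[(3E,7Z)-7-({[tert-butyl(dimethyl)silyl]oxy}methyl)-8-iodo-3-methylocta-3,7-dien-1-yl]-3-methylideneoxolan-2-one | C=C1C(=O)O[C@@H](/C=C(\C)CCO[Si](C)(C)C(C)(C)C)[C@@H]1CC/C(C)=C/CC/C(CO[Si](C)(C)C(C)(C)C)=C/I | intermediate (not isolated)
22 | (4R,5S)-5-[(1E)-4-hydroxy-2-methylbut-1-en-1-yl]-4-[(3E,7Z)-7-(hydroxymethyl)-8-iodo-3-methylocta-3,7-dien-1-yl]-3-methylideneoxolan-2-one | C=C1C(=O)O[C@@H](/C=C(\C)CCO)[C@@H]1CC/C(C)=C/CC/C(CO)=C/I | intermediate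
23 | (4R,5S)-4-[(3E,7Z)-7-formyl-8-iodo-3-methylocta-3,7-dien-1-yl]-5-[(1E)-4-hydroxy-2-methylbut-1-en-1-yl]-3-methylideneoxolan-2-one | C=C1C(=O)O[C@@H](/C=C(\C)CCO)[C@@H]1CC/C(C)=C/CC/C(C=O)=C/I | intermediate
24 | (2Z,5E)-8-{(2S,3R)-2-[(1E)-4-hydroxy-2-methylbut-1-en-1-yl]-4-methylidene-5-oxooxolan-3-yl}-2-(iodomethylidene)-6-methyloct-5-enoic acid | C=C1C(=O)O[C@@H](/C=C(\C)CCO)[C@@H]1CC/C(C)=C/CC/C(C(=O)O)=C/I | intermediate
25 | methyl (2Z,5E)-8-{(2S,3R)-2-[(1E)-4-hydroxy-2-methylbut-1-en-1-yl]-4-methylidene-5-oxooxolan-3-yl}-2-(iodomethylidene)-6-methyloct-5-enoate | C=C1C(=O)O[C@@H](/C=C(\C)CCO)[C@@H]1CC/C(C)=C/CC/C(C(=O)OC)=C/I | intermediate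
26 | methyl (2Z,5E)-2-(iodomethylidene)-6-methyl-8-{(2S,3R)-4-methylidene-2-[(1E)-2-methyl-4-oxobut-1-en-1-yl]-5-oxooxolan-3-yl}oct-5-enoate | C=C1C(=O)O[C@@H](/C=C(\C)CC=O)[C@@H]1CC/C(C)=C/CC/C(C(=O)OC)=C/I | intermediate
27 | macrocyclic (Z)-γ-hydroxy enoate: ovatodiolide with the butenolide opened to the C19 methyl ester and the free 10R hydroxyl (1R,10R,14S; 4E,8Z,12E) | C=C1C(=O)O[C@H]2/C=C(\C)C[C@@H](O)/C=C(C(=O)OC)/CC/C=C(C)/CC[C@H]12 | intermediate (not isolated)
28 | ovatodiolide (1R,10R,14S; 4E,12E) | C=C1C(=O)O[C@H]2/C=C(\C)C[C@@H]3C=C(CC/C=C(C)/CC[C@H]12)C(=O)O3 | intermediate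
29 | 4-methylene-5β-hydroperoxyovatodiolide (1R,5R,10R,14S; 12E) | C=C1C(=O)O[C@H]2/C=C(\C)C[C@@H]3C=C(CC[C@@H](OO)C(=C)CC[C@H]12)C(=O)O3 | target

Total step count: 17. Longest linear sequence: 14 steps (steps 1–7 and 11–17); steps 8–10 make the second fragment.

Steps most likely to fail

Step 16. The attack of the alkenylchromium on the C10 aldehyde may show poor facial selectivity, because the existing stereocentres are remote from C10, and the closure may also compete with oligomerisation. The fallback sets out from 26 and replaces kinetic control in the ring closure by stereochemical editing of the butenolide afterwards. The cyclisation is run as in step 16 and the C10 epimer, 10-epi-ovatodiolide F1, is kept. TBSOTf and Et3N (CH2Cl2, 0 °C) convert it into the 2-silyloxyfuran F2, in which C10 is trigonal. Protodesilylation (HF·pyridine, THF, −40 °C) reprotonates C10 under the facial bias of the macrocycle, the epimers are separated and F1 is recycled. The fallback comes back to the route at 28.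

Step 11. The ester-substituted allylboronate is a weak nucleophile, so activation by the phosphoric acid may be too slow and the uncatalysed background reaction would erode the enantioselectivity. If only the sense of induction is wrong, the (S)-catalyst is used. The fallback sets out from 11 and moves the control element into the reagent. Carboxylation (LiN(i-Pr)2, THF, −78 °C; CO2) gives the ynoic acid F3. Esterification with 8-phenylmenthol of the appropriate hand (DCC, DMAP, CH2Cl2) gives the 8-phenylmenthyl ynoate F4. Hydroalumination and borylmethylation as in step 7 give the 8-phenylmenthyl allylboronate F5. Its Sc(OTf)3-catalysed addition to 19 (toluene, −78 → 0 °C) gives the borate adduct F6, the aryl group of the auxiliary shielding one face of the enoate. Acid methanolysis as in step 11 expels the auxiliary on lactonisation and the fallback comes back at 22 by way of 21. The enantiomer of the auxiliary that leads to the (4R,5S)-lactone is assigned by a test reaction.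

Step 17. Hydrogen abstraction from C6 instead of C18 would give the tertiary 4-hydroperoxide, attack on the inner face of the olefin would give the C5 epimer, and the C12=C13 olefin may be over-oxygenated. The fallback sets out from 28 and separates the C–O bond formation from the olefin shift. Ene-type chlorination with hypochlorous acid (Ca(OCl)2, CO2, CH2Cl2/H2O, 0 °C) can place the heteroatom only at C5 and moves the double bond to C4=C18, giving the allylic chloride F7. Silver-assisted perhydrolysis (AgOTf, anhydrous H2O2, Et2O, 0 °C) then replaces chloride by the hydroperoxy group, and the fallback comes back at 29.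

Further compounds
F1 | step 16 | 10-epi-ovatodiolide (1R,10S,14S) | C=C1C(=O)O[C@H]2/C=C(\C)C[C@H]3C=C(CC/C=C(C)/CC[C@H]12)C(=O)O3
F2 | step 16 | 2-(tert-butyldimethylsilyloxy)furan derived from the butenolide of 28 and F1 (C10 trigonal; 1R,14S) | C=C1C(=O)O[C@H]2/C=C(\C)Cc3cc(CC/C=C(C)/CC[C@H]12)c(O[Si](C)(C)C(C)(C)C)o3
F3 | step 11 | (6E,10Z)-10-{[tert-butyl(dimethyl)silyl]oxymethyl}-11-iodo-6-methylundeca-6,10-dien-2-ynoic acid | CC(C)(C)[Si](C)(C)OC/C(=C\I)CC/C=C(\C)CCC#CC(=O)O
F4 | step 11 | 8-phenylmenthyl ester of F3 (one enantiomer; configuration of the auxiliary not encoded in the SMILES of F4–F6) | CC(C)(C)[Si](C)(C)OC/C(=C\I)CC/C=C(\C)CCC#CC(=O)OC1CC(C)CCC1C(C)(C)c1ccccc1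
F5 | step 11 | 8-phenylmenthyl analogue of allylboronate 14 (2Z,6E,10Z) | CC(C)(C)[Si](C)(C)OC/C(=C\I)CC/C=C(\C)CC/C=C(\C(=O)OC1CC(C)CCC1C(C)(C)c1ccccc1)CB1OC(C)(C)C(C)(C)O1
F6 | step 11 | 8-phenylmenthyl analogue of borate 20 (3R; 1S in the side chain) | O=C(OC1CC(C)CCC1C(C)(C)c1ccccc1)C(=C)[C@@H](CC/C(C)=C/CC/C(CO[Si](C)(C)C(C)(C)C)=C/I)[C@@H](OB1OC(C)(C)C(C)(C)O1)/C=C(\C)CCO[Si](C)(C)C(C)(C)C
F7 | step 17 | 5-chloro-4-methylene derivative of ovatodiolide (4(18)-ene; mixture of C5 epimers) | C=C1C(=O)O[C@H]2/C=C(\C)C[C@@H]3C=C(CCC(Cl)C(=C)CC[C@H]12)C(=O)O3
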